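**Retrosynthetic overview**
- The target is released last from its 18,21-di-O-methyl ether ((NH4)2Ce(NO3)6 oxidation, Na2S2O4 reduction). Its C12 methoxy group comes from chelation-controlled reduction and methylation of a macrocyclic C12 ketone.
- Key disconnection C12–C13: the 19-membered ring is closed by a nickel-mediated radical acyl–alkyl coupling of a primary C13 alkyl bromide with the activated C12 carboxylic acid.
- The open chain comes from a C3–C4 Hiyama–Denmark coupling of an anilide-bound (Z)-vinyl iodide (east) with a cyclic alkenylsiloxane (west). The C4=C5 Z geometry is fixed beforehand in a temporary six-membered oxasilacycle made by ring-closing metathesis.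
- Stereocentres: one batch of Brown (Z)-crotylborane sets C14/C15 and C10/C11 in two crotylborations, and a γ-methoxyallylboration sets C6/C7. C8=C9 (Z) comes from an α-iodo Wittig olefination followed by formylation, and C2=C3 (Z) from carbomagnesiation of propargyl alcohol.
- Ring order: arene (hydroquinone, present from the start), then the temporary oxasilacycle (formed and opened), then the macrolactam ring by the radical step.

Assumption: the alkene geometry is read literally from the SMILES (C2=C3, C4=C5 and C8=C9 all Z, i.e. C1/C4, C3/C6 and C7/C10 cis); atoms are numbered C1 (amide C=O) to C15 (benzylic carbon) and C16–C21 in the arene, as in the ansamycins.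

**Route**

Step 1
Reactants: 1 hydroquinone
Product: 2 4-methoxyphenol
Conditions: Me2SO4 (0.9 equiv), NaOH, H2O, 20 °C
Reagents that add atoms: dimethyl sulfate COS(=O)(=O)OC
Why: Williamson mono-O-methylation of the symmetrical diphenol with a deficit of alkylating agent stops mainly at the monoether (unreacted 1 is recycled) and creates no stereocentre.

Step 2
Reactants: 2 4-methoxyphenol
Product: 3 2-hydroxy-5-methoxybenzaldehyde
Conditions: MgCl2, Et3N, (CH2O)n, MeCN, reflux
Reagents that add atoms: paraformaldehyde C=O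
Why: Casnati–Skattebøl ortho-formylation, in which the magnesium phenoxide delivers formaldehyde only ortho to the OH and a second formaldehyde oxidises the benzylic alkoxide to the aldehyde by hydride transfer.

Step 3
Reactants: 3 2-hydroxy-5-methoxybenzaldehyde
Product: 4 2-hydroxy-5-methoxy-3-nitrobenzaldehyde
Conditions: HNO3 (65%), AcOH, 10 → 20 °C
Reagents that add atoms: nitric acid O[N+](=O)[O-]
Why: Electrophilic aromatic nitration goes to the only free position ortho to the phenol OH (para is blocked by OMe), which is also meta to the formyl group.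

Step 4
Reactants: 4 2-hydroxy-5-methoxy-3-nitrobenzaldehyde
Product: 5 2,5-dimethoxy-3-nitrobenzaldehyde
Conditions: MeI, K2CO3, DMF, 40 °C
Reagents that add atoms: iodomethane CI
Why: Williamson methylation of the acidic ortho-nitrophenol gives the dimethyl-protected hydroquinone, with the nitro group as a robust masked amine.

Step 5
Reactants: 6 cis-but-2-ene
Product: 7 (Z)-crotyldiisopinocampheylborane (THF solution kept at −78 °C, one batch sized for steps 6 and 13)
Conditions: KOt-Bu, n-BuLi, THF, −78 → −45 °C; (+)-Ipc2BOMe [from (−)-α-pinene], −78 °C; BF3·OEt2, −78 °C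
Reagents that add atoms: (+)-B-methoxydiisopinocampheylborane COB([C@H]1C[C@H]2C[C@H](C2(C)C)[C@@H]1C)[C@H]1C[C@H]2C[C@H](C2(C)C)[C@@H]1C
Why: Brown reagent preparation, in which Schlosser-base metalation of cis-but-2-ene gives (Z)-crotylpotassium, its borate with (+)-Ipc2BOMe loses methoxide to BF3, and the Z geometry of the resulting crotylborane holds as long as the solution stays below −45 °C, so the batch can be divided by cannula; no new stereocentre is formed.

Step 6
Reactants: 5 2,5-dimethoxy-3-nitrobenzaldehyde; 7 (Z)-crotyldiisopinocampheylborane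
Product: 8 (1R,2S)-1-(2,5-dimethoxy-3-nitrophenyl)-2-methylbut-3-en-1-ol
Conditions: 7 (first portion of the THF solution from step 5), then 5, THF, −78 °C; HOCH2CH2NH2, 20 °C
Reagents that add atoms: none
Why: Brown asymmetric crotylboration, in which the (Z)-crotylborane reacts through a closed chair transition state to give the syn adduct and the isopinocampheyl groups from (−)-α-pinene direct attack to the re face of the aldehyde, setting C15 (R) and C14 (S).

Step 7
Reactants: 8 (1R,2S)-1-(2,5-dimethoxy-3-nitrophenyl)-2-methylbut-3-en-1-ol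
Product: 9 2,5-dimethoxy-1-[(1R,2S)-1-methoxy-2-methylbut-3-enyl]-3-nitrobenzene
Conditions: NaH, MeI, THF, 0 → 20 °C
Reagents that add atoms: iodomethane CI
Why: Williamson etherification installs the C15 methyl ether while no N–H is present, without touching the stereocentres.

Step 8
Reactants: 9 2,5-dimethoxy-1-[(1R,2S)-1-methoxy-2-methylbut-3-enyl]-3-nitrobenzene
Product: 12 (2S,3R)-3-(2,5-dimethoxy-3-nitrophenyl)-3-methoxy-2-methylpropan-1-ol, via secondary ozonide 10 (not isolated), via aldehyde 11 (not isolated)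
Conditions: O3, CH2Cl2, −78 °C; then NaBH4, EtOH, −78 → 20 °C
Reagents that add atoms: ozone [O-][O+]=O
Why: Ozonolysis with reductive work-up removes the terminal carbon and gives the C13 primary alcohol, the electron-poor nitroarene being inert to ozone and the α-centre staying intact at low temperature.

Step 9
Reactants: 12 (2S,3R)-3-(2,5-dimethoxy-3-nitrophenyl)-3-methoxy-2-methylpropan-1-ol
Product: 13 (2S,3R)-3-(3-amino-2,5-dimethoxyphenyl)-3-methoxy-2-methylpropan-1-ol
Conditions: Zn dust (10 equiv), NH4Cl, EtOH/H2O, 60 °C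
Reagents that add atoms: none
Why: Zinc/ammonium chloride reduction of the nitroarene, run with excess zinc and gentle heating so that the hydroxylamine stage is carried through to the aniline, is near-neutral and leaves the benzylic methyl ether untouched.

Step 10
Reactants: 14 prop-2-yn-1-ol
Product: 16 (Z)-3-iodo-2-methylprop-2-en-1-ol, via cyclic alkenylmagnesium alkoxide 15 (not isolated)
Conditions: MeMgBr (2.5 equiv), CuI (10 mol%), THF, −10 → 20 °C; then I2, −40 → 0 °C
Reagents that add atoms: methylmagnesium bromide C[Mg]Br; iodine II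
Why: Copper-catalysed hydroxyl-directed carbomagnesiation places methyl on C2 and magnesium on C3 cis to CH2O in a five-membered chelate, and iodinolysis with retention fixes the geometry that becomes C2=C3 (Z).

Step 11
Reactants: 16 (Z)-3-iodo-2-methylprop-2-en-1-ol
Product: 18 (Z)-3-iodo-2-methylprop-2-enoic acid, via (Z)-3-iodo-2-methylprop-2-enal 17 (not isolated)
Conditions: TEMPO (10 mol%), PhI(OAc)2 (2.2 equiv), MeCN/H2O, 20 °C
Reagents that add atoms: water O
Why: Oxoammonium (TEMPO) oxidation of the allylic alcohol through the aldehyde hydrate to the acid is non-acidic and non-basic, so the Z alkene is kept.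

Step 12
Reactants: 13 (2S,3R)-3-(3-amino-2,5-dimethoxyphenyl)-3-methoxy-2-methylpropan-1-ol; 18 (Z)-3-iodo-2-methylprop-2-enoic acid
Product: 19 (2Z)-N-{3-[(1R,2S)-3-hydroxy-1-methoxy-2-methylpropyl]-2,5-dimethoxyphenyl}-3-iodo-2-methylprop-2-enamide
Conditions: EDC·HCl, HOAt, CH2Cl2, 0 → 20 °C
Reagents that add atoms: none
Why: Carbodiimide amide coupling acylates the aniline in preference to the primary alcohol because no acyl-transfer catalyst is present, forming the N–C1 bond early without N-protection.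

Step 13
Reactants: 20 ethyl glyoxylate; 7 (Z)-crotyldiisopinocampheylborane
Product: 21 ethyl (2R,3S)-2-hydroxy-3-methylpent-4-enoate
Conditions: 7 (second portion of the THF solution from step 5), then freshly distilled 20, THF, −78 °C; HOCH2CH2NH2, 20 °C
Reagents that add atoms: none
Why: Brown asymmetric crotylboration of the glyoxylate aldehyde gives, by the same chair transition state and re-face attack as in step 6, the syn adduct with C11 (R) and C10 (S).

Step 14
Reactants: 21 ethyl (2R,3S)-2-hydroxy-3-methylpent-4-enoate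
Product: 22 ethyl (2R,3S)-2-methoxy-3-methylpent-4-enoate
Conditions: MeI, Ag2O, 4 Å MS, Et2O, 35 °C
Reagents that add atoms: iodomethane CI
Why: Purdie methylation is non-basic, so the α-hydroxy ester is etherified without epimerisation at C11.

Step 15
Reactants: 22 ethyl (2R,3S)-2-methoxy-3-methylpent-4-enoate
Product: 24 ethyl (2R,3R)-2-methoxy-3-methyl-4-oxobutanoate, via secondary ozonide 23 (not isolated)
Conditions: O3, CH2Cl2, −78 °C; then Me2S, −78 → 20 °C
Reagents that add atoms: ozone [O-][O+]=O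
Why: Ozonolysis with neutral reductive work-up gives the C9 aldehyde, which is used crude so that C10 does not epimerise (the descriptor changes only through priorities).

Step 16
Reactants: 24 ethyl (2R,3R)-2-methoxy-3-methyl-4-oxobutanoate
Product: 25 ethyl (2R,3S,4Z)-5-iodo-2-methoxy-3-methylhex-4-enoate
Conditions: EtPPh3+ I−, n-BuLi, THF, 20 °C; I2, −78 °C; NaN(SiMe3)2, −78 °C; then 24, −78 → −20 °C
Reagents that add atoms: ethyltriphenylphosphonium iodide CC[P+](c1ccccc1)(c1ccccc1)c1ccccc1.[I-]; iodine II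
Why: Stork–Zhao-type α-iodo Wittig olefination with the non-stabilised iodo-ylide gives kinetically the (Z)-2-iodoalkene with iodine cis to C10, exactly the C8=C9 geometry needed.

Step 17
Reactants: 25 ethyl (2R,3S,4Z)-5-iodo-2-methoxy-3-methylhex-4-enoate
Product: 26 ethyl (2R,3S,4Z)-2-methoxy-3,5-dimethyl-6-oxohex-4-enoate
Conditions: Pd(PPh3)4 (5 mol%), CO (3 atm), Bu3SnH (slow addition), THF, 50 °C
Reagents that add atoms: carbon monoxide [C-]#[O+]
Why: Palladium-catalysed reductive carbonylation (formylation) of the alkenyl iodide proceeds with retention of geometry and tolerates the ester, giving the (Z)-enal with C7 cis to C10.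

Step 18
Reactants: 26 ethyl (2R,3S,4Z)-2-methoxy-3,5-dimethyl-6-oxohex-4-enoate; 27 allyl methyl ether
Product: 29 ethyl (2R,3S,4Z,6S,7S)-6-hydroxy-2,7-dimethoxy-3,5-dimethylnona-4,8-dienoate, via (Z)-3-methoxyallyldiisopinocampheylborane 28 (not isolated)
Conditions: 27, s-BuLi, THF, −78 °C; (+)-Ipc2BOMe; BF3·OEt2; then 26, −78 °C; HOCH2CH2NH2, 20 °C
Reagents that add atoms: none
Why: Brown (Z)-γ-methoxyallylboration adds 1,2 to the enal through a chair transition state, giving the syn methoxy alcohol with re-face control and setting C7 (S) and C6 (S) together with the C6 methyl ether.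

Step 19
Reactants: 29 ethyl (2R,3S,4Z,6S,7S)-6-hydroxy-2,7-dimethoxy-3,5-dimethylnona-4,8-dienoate; 30 chloro(dimethyl)vinylsilane
Product: 31 ethyl (2R,3S,4Z,6S,7S)-6-{[ethenyl(dimethyl)silyl]oxy}-2,7-dimethoxy-3,5-dimethylnona-4,8-dienoate
Conditions: Et3N, DMAP (5 mol%), CH2Cl2, 0 °C
Reagents that add atoms: none
Why: Silylation of the C7 hydroxyl attaches the vinylsilane whose α-carbon becomes C4 and tethers it for ring closure.

Step 20
Reactants: 31 ethyl (2R,3S,4Z,6S,7S)-6-{[ethenyl(dimethyl)silyl]oxy}-2,7-dimethoxy-3,5-dimethylnona-4,8-dienoate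
Product: 32 ethyl (2R,3S,4Z)-2-methoxy-5-[(5S,6S)-5-methoxy-2,2-dimethyl-5,6-dihydro-2H-1,2-oxasilin-6-yl]-3-methylhex-4-enoate
Conditions: Mo(=CHCMe2Ph)(=N-2,6-i-Pr2C6H3)[OCMe(CF3)2]2 (8 mol%), C6H6, 20 °C
Reagents that add atoms: none
Why: Ring-closing metathesis of the vinylsilyl ether with the terminal vinyl group (the trisubstituted C8=C9 alkene is inert) gives a six-membered oxasilacycle, which can only hold a cis C4=C5 double bond.

Step 21
Reactants: 19 (2Z)-N-{3-[(1R,2S)-3-hydroxy-1-methoxy-2-methylpropyl]-2,5-dimethoxyphenyl}-3-iodo-2-methylprop-2-enamide; 32 ethyl (2R,3S,4Z)-2-methoxy-5-[(5S,6S)-5-methoxy-2,2-dimethyl-5,6-dihydro-2H-1,2-oxasilin-6-yl]-3-methylhex-4-enoate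
Product: 33 ethyl (2R,3S,4Z,6S,7S,8Z,10Z)-6-hydroxy-12-({3-[(1R,2S)-3-hydroxy-1-methoxy-2-methylpropyl]-2,5-dimethoxyphenyl}amino)-2,7-dimethoxy-3,5,11-trimethyl-12-oxododeca-4,8,10-trienoate
Conditions: Pd(dba)2 (5 mol%), Bu4NF (2.2 equiv), THF, 20 °C
Reagents that add atoms: none
Why: Fluoride-promoted Hiyama–Denmark cross-coupling of the cyclic alkenylsiloxane with the alkenyl iodide is stereoretentive at both partners, so it joins C3 to C4 as the (2Z,4Z)-diene and frees the C7 hydroxyl.

Step 22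
Reactants: 33 ethyl (2R,3S,4Z,6S,7S,8Z,10Z)-6-hydroxy-12-({3-[(1R,2S)-3-hydroxy-1-methoxy-2-methylpropyl]-2,5-dimethoxyphenyl}amino)-2,7-dimethoxy-3,5,11-trimethyl-12-oxododeca-4,8,10-trienoate
Product: 34 ethyl (2R,3S,4Z,6S,7S,8Z,10Z)-12-({3-[(1R,2R)-3-bromo-1-methoxy-2-methylpropyl]-2,5-dimethoxyphenyl}amino)-6-hydroxy-2,7-dimethoxy-3,5,11-trimethyl-12-oxododeca-4,8,10-trienoate
Conditions: CBr4 (1.05 equiv), PPh3, CH2Cl2, −20 → 0 °C
Reagents that add atoms: tetrabromomethane BrC(Br)(Br)Br
Why: Appel bromination converts the primary C13 alcohol much faster than the hindered secondary C7 alcohol and, being iodine-free, does not isomerise the Z,Z-diene.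

Step 23
Reactants: 34 ethyl (2R,3S,4Z,6S,7S,8Z,10Z)-12-({3-[(1R,2R)-3-bromo-1-methoxy-2-methylpropyl]-2,5-dimethoxyphenyl}amino)-6-hydroxy-2,7-dimethoxy-3,5,11-trimethyl-12-oxododeca-4,8,10-trienoate
Product: 36 ethyl (2R,3S,4Z,6S,7S,8Z,10Z)-12-({3-[(1R,2R)-3-bromo-1-methoxy-2-methylpropyl]-2,5-dimethoxyphenyl}amino)-6-(carbamoyloxy)-2,7-dimethoxy-3,5,11-trimethyl-12-oxododeca-4,8,10-trienoate, via N-trichloroacetyl carbamate 35 (not isolated)
Conditions: Cl3CC(O)NCO, CH2Cl2, 0 °C; then Al2O3 (neutral), 20 °C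
Reagents that add atoms: trichloroacetyl isocyanate O=C=NC(=O)C(Cl)(Cl)Cl
Why: Kočovský carbamoylation, in which the acyl isocyanate adds cleanly to the C7 alcohol and neutral alumina cleaves the trichloroacetyl group without transesterifying the ethyl ester.

Step 24
Reactants: 36 ethyl (2R,3S,4Z,6S,7S,8Z,10Z)-12-({3-[(1R,2R)-3-bromo-1-methoxy-2-methylpropyl]-2,5-dimethoxyphenyl}amino)-6-(carbamoyloxy)-2,7-dimethoxy-3,5,11-trimethyl-12-oxododeca-4,8,10-trienoate
Product: 37 (2R,3S,4Z,6S,7S,8Z,10Z)-12-({3-[(1R,2R)-3-bromo-1-methoxy-2-methylpropyl]-2,5-dimethoxyphenyl}amino)-6-(carbamoyloxy)-2,7-dimethoxy-3,5,11-trimethyl-12-oxododeca-4,8,10-trienoic acid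
Conditions: Me3SnOH, ClCH2CH2Cl, 70 °C; then 5% aq HCl
Reagents that add atoms: trimethyltin hydroxide C[Sn](C)(C)O
Why: Trimethyltin hydroxide cleaves the unhindered α-methoxy ethyl ester under essentially neutral conditions that spare the carbamate, the alkyl bromide and the C11 centre.

Step 25
Reactants: 37 (2R,3S,4Z,6S,7S,8Z,10Z)-12-({3-[(1R,2R)-3-bromo-1-methoxy-2-methylpropyl]-2,5-dimethoxyphenyl}amino)-6-(carbamoyloxy)-2,7-dimethoxy-3,5,11-trimethyl-12-oxododeca-4,8,10-trienoic acid
Product: 39 macrocyclic C12 ketone (18,21-di-O-methyl-12-demethoxy-12-oxo derivative of the target), via mixed tert-butyl carbonic anhydride 38 (not isolated)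
Conditions: Boc2O, MgCl2, THF, 25 °C; then syringe-pump addition (12 h) to NiBr2(diglyme) (30 mol%), 4,4'-di-tert-butyl-2,2'-bipyridine (35 mol%), Zn, NaI, DMA/THF, 25 °C, final 1 mM
Reagents that add atoms: none
Why: Proposed new method: intramolecular version of the nickel-catalysed reductive ketone synthesis from carboxylic acids and alkyl halides, in which zerovalent nickel inserts into mixed anhydride 38 to give an acyl–nickel species, monovalent nickel abstracts the halogen from C13 (bromide, or iodide after exchange with NaI) to give a primary alkyl radical, and radical capture followed by reductive elimination from trivalent nickel forms the C12–C13 bond and closes the 19-membered ring under high dilution, with no new stereocentre and the C11 centre untouched; the closest known reactions are the intermolecular nickel/zinc acid–alkyl halide ketone coupling with Boc2O activation and the nickel-mediated thioester–alkyl iodide ketone couplings used to join large polyether fragments.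

Step 26
Reactants: 39 macrocyclic C12 ketone (18,21-di-O-methyl-12-demethoxy-12-oxo derivative of the target)
Product: 40 macrocyclic (12S)-alcohol (12-O-demethyl-18,21-di-O-methyl derivative of the target)
Conditions: Zn(BH4)2, Et2O/CH2Cl2, −30 °C
Reagents that add atoms: none
Why: Chelation-controlled (Cram-chelate) reduction, in which zinc bridges the ketone and the C11 methoxy oxygen and hydride enters from the face of the C11 hydrogen, giving the 11,12-anti product with C12 (S).

Step 27
Reactants: 40 macrocyclic (12S)-alcohol (12-O-demethyl-18,21-di-O-methyl derivative of the target)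
Product: 41 18,21-di-O-methyl ether of the target
Conditions: Me3OBF4, 1,8-bis(dimethylamino)naphthalene, 4 Å MS, CH2Cl2, 20 °C
Reagents that add atoms: trimethyloxonium tetrafluoroborate C[O+](C)C.F[B-](F)(F)F
Why: Meerwein methylation buffered by the hindered amine alkylates the secondary alcohol without a strong base, and the much less nucleophilic anilide and carbamate groups are expected to be left alone with a small excess of the salt.

Step 28
Reactants: 41 18,21-di-O-methyl ether of the target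
Product: 43 target hydroquinone (2Z,4Z,8Z; 6S,7S,10S,11R,12S,14S,15R), via benzoquinone 42 (not isolated)
Conditions: (NH4)2Ce(NO3)6, MeCN/H2O, −10 °C; then aq Na2S2O4, EtOAc, 20 °C
Reagents that add atoms: water O
Why: Oxidative demethylation of the 1,4-dimethoxyarene by tetravalent cerium gives the para-quinone (the only one possible from this substitution pattern), and dithionite reduces it in the same flask to the hydroquinone.

**Compound list**
1 | hydroquinone | Oc1ccc(O)cc1 | starting material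
2 | 4-methoxyphenol | COc1ccc(O)cc1 | intermediate
3 | 2-hydroxy-5-methoxybenzaldehyde | COc1ccc(O)c(C=O)c1 | intermediate
4 | 2-hydroxy-5-methoxy-3-nitrobenzaldehyde | COc1cc(C=O)c(O)c([N+](=O)[O-])c1 | intermediate
5 | 2,5-dimethoxy-3-nitrobenzaldehyde | COc1cc(C=O)c(OC)c([N+](=O)[O-])c1 | intermediate
6 | cis-but-2-ene | C/C=C\C | starting material
7 | (Z)-but-2-enylbis[(1S,2R,3S,5S)-2,6,6-trimethylbicyclo[3.1.1]hept-3-yl]borane, the (Z)-crotyldiisopinocampheylborane from (−)-α-pinene | C/C=C\CB([C@H]1C[C@H]2C[C@H](C2(C)C)[C@@H]1C)[C@H]1C[C@H]2C[C@H](C2(C)C)[C@@H]1C | intermediate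
8 | (1R,2S)-1-(2,5-dimethoxy-3-nitrophenyl)-2-methylbut-3-en-1-ol | C=C[C@H](C)[C@@H](O)c1cc(OC)cc([N+](=O)[O-])c1OC | intermediate
9 | 2,5-dimethoxy-1-[(1R,2S)-1-methoxy-2-methylbut-3-enyl]-3-nitrobenzene | C=C[C@H](C)[C@@H](OC)c1cc(OC)cc([N+](=O)[O-])c1OC | intermediate
10 | secondary ozonide of 9 (1,2,4-trioxolane at the former vinyl group; C14 and C15 as in 9; trioxolane carbon unspecified) | C1OC(OO1)[C@H](C)[C@@H](OC)c1cc(OC)cc([N+](=O)[O-])c1OC | intermediate
11 | (2R,3R)-3-(2,5-dimethoxy-3-nitrophenyl)-3-methoxy-2-methylpropanal | O=C[C@H](C)[C@@H](OC)c1cc(OC)cc([N+](=O)[O-])c1OC | intermediate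
12 | (2S,3R)-3-(2,5-dimethoxy-3-nitrophenyl)-3-methoxy-2-methylpropan-1-ol | OC[C@H](C)[C@@H](OC)c1cc(OC)cc([N+](=O)[O-])c1OC | intermediate
13 | (2S,3R)-3-(3-amino-2,5-dimethoxyphenyl)-3-methoxy-2-methylpropan-1-ol | OC[C@H](C)[C@@H](OC)c1cc(OC)cc(N)c1OC | intermediate
14 | prop-2-yn-1-ol | C#CCO | starting material
15 | 4-methyl-2,5-dihydro-1,2-oxamagnesole (cyclic alkenylmagnesium alkoxide; Mg cis to CH2O) | CC1=C[Mg]OC1 | intermediate
16 | (Z)-3-iodo-2-methylprop-2-en-1-ol | OC/C(C)=C\I | intermediate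
17 | (Z)-3-iodo-2-methylprop-2-enal | O=C/C(C)=C\I | intermediate
18 | (Z)-3-iodo-2-methylprop-2-enoic acid | OC(=O)/C(C)=C\I | intermediate
19 | (2Z)-N-{3-[(1R,2S)-3-hydroxy-1-methoxy-2-methylpropyl]-2,5-dimethoxyphenyl}-3-iodo-2-methylprop-2-enamide | OC[C@H](C)[C@@H](OC)c1cc(OC)cc(NC(=O)/C(C)=C\I)c1OC | intermediate
20 | ethyl glyoxylate | CCOC(=O)C=O | starting material
21 | ethyl (2R,3S)-2-hydroxy-3-methylpent-4-enoate | C=C[C@H](C)[C@@H](O)C(=O)OCC | intermediate
22 | ethyl (2R,3S)-2-methoxy-3-methylpent-4-enoate | C=C[C@H](C)[C@@H](OC)C(=O)OCC | intermediate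
23 | secondary ozonide of 22 (1,2,4-trioxolane at the former vinyl group; trioxolane carbon unspecified) | C1OC(OO1)[C@H](C)[C@@H](OC)C(=O)OCC | intermediate
24 | ethyl (2R,3R)-2-methoxy-3-methyl-4-oxobutanoate | O=C[C@H](C)[C@@H](OC)C(=O)OCC | intermediate
25 | ethyl (2R,3S,4Z)-5-iodo-2-methoxy-3-methylhex-4-enoate | I/C(C)=C\[C@H](C)[C@@H](OC)C(=O)OCC | intermediate
26 | ethyl (2R,3S,4Z)-2-methoxy-3,5-dimethyl-6-oxohex-4-enoate | O=C/C(C)=C\[C@H](C)[C@@H](OC)C(=O)OCC | intermediate
27 | allyl methyl ether | COCC=C | starting material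
28 | [(Z)-3-methoxyprop-2-enyl]bis[(1S,2R,3S,5S)-2,6,6-trimethylbicyclo[3.1.1]hept-3-yl]borane | CO/C=C\CB([C@H]1C[C@H]2C[C@H](C2(C)C)[C@@H]1C)[C@H]1C[C@H]2C[C@H](C2(C)C)[C@@H]1C | intermediate
29 | ethyl (2R,3S,4Z,6S,7S)-6-hydroxy-2,7-dimethoxy-3,5-dimethylnona-4,8-dienoate | C=C[C@H](OC)[C@@H](O)/C(C)=C\[C@H](C)[C@@H](OC)C(=O)OCC | intermediate
30 | chloro(dimethyl)vinylsilane | C=C[Si](C)(C)Cl | starting material
31 | ethyl (2R,3S,4Z,6S,7S)-6-{[ethenyl(dimethyl)silyl]oxy}-2,7-dimethoxy-3,5-dimethylnona-4,8-dienoate | C=C[C@H](OC)[C@@H](O[Si](C)(C)C=C)/C(C)=C\[C@H](C)[C@@H](OC)C(=O)OCC | intermediate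
32 | ethyl (2R,3S,4Z)-2-methoxy-5-[(5S,6S)-5-methoxy-2,2-dimethyl-5,6-dihydro-2H-1,2-oxasilin-6-yl]-3-methylhex-4-enoate | CO[C@H]1C=C[Si](C)(C)O[C@H]1/C(C)=C\[C@H](C)[C@@H](OC)C(=O)OCC | intermediate
33 | ethyl (2R,3S,4Z,6S,7S,8Z,10Z)-6-hydroxy-12-({3-[(1R,2S)-3-hydroxy-1-methoxy-2-methylpropyl]-2,5-dimethoxyphenyl}amino)-2,7-dimethoxy-3,5,11-trimethyl-12-oxododeca-4,8,10-trienoate | OC[C@H](C)[C@@H](OC)c1cc(OC)cc(NC(=O)/C(C)=C\C=C/[C@H](OC)[C@@H](O)/C(C)=C\[C@H](C)[C@@H](OC)C(=O)OCC)c1OC | intermediate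
34 | ethyl (2R,3S,4Z,6S,7S,8Z,10Z)-12-({3-[(1R,2R)-3-bromo-1-methoxy-2-methylpropyl]-2,5-dimethoxyphenyl}amino)-6-hydroxy-2,7-dimethoxy-3,5,11-trimethyl-12-oxododeca-4,8,10-trienoate | BrC[C@H](C)[C@@H](OC)c1cc(OC)cc(NC(=O)/C(C)=C\C=C/[C@H](OC)[C@@H](O)/C(C)=C\[C@H](C)[C@@H](OC)C(=O)OCC)c1OC | intermediate
35 | N-trichloroacetyl carbamate of 34 at the C7 oxygen | BrC[C@H](C)[C@@H](OC)c1cc(OC)cc(NC(=O)/C(C)=C\C=C/[C@H](OC)[C@@H](OC(=O)NC(=O)C(Cl)(Cl)Cl)/C(C)=C\[C@H](C)[C@@H](OC)C(=O)OCC)c1OC | intermediate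
36 | ethyl (2R,3S,4Z,6S,7S,8Z,10Z)-12-({3-[(1R,2R)-3-bromo-1-methoxy-2-methylpropyl]-2,5-dimethoxyphenyl}amino)-6-(carbamoyloxy)-2,7-dimethoxy-3,5,11-trimethyl-12-oxododeca-4,8,10-trienoate | BrC[C@H](C)[C@@H](OC)c1cc(OC)cc(NC(=O)/C(C)=C\C=C/[C@H](OC)[C@@H](OC(N)=O)/C(C)=C\[C@H](C)[C@@H](OC)C(=O)OCC)c1OC | intermediate
37 | (2R,3S,4Z,6S,7S,8Z,10Z)-12-({3-[(1R,2R)-3-bromo-1-methoxy-2-methylpropyl]-2,5-dimethoxyphenyl}amino)-6-(carbamoyloxy)-2,7-dimethoxy-3,5,11-trimethyl-12-oxododeca-4,8,10-trienoic acid | BrC[C@H](C)[C@@H](OC)c1cc(OC)cc(NC(=O)/C(C)=C\C=C/[C@H](OC)[C@@H](OC(N)=O)/C(C)=C\[C@H](C)[C@@H](OC)C(=O)O)c1OC | intermediate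
38 | mixed anhydride of acid 37 with tert-butyl hydrogen carbonate | BrC[C@H](C)[C@@H](OC)c1cc(OC)cc(NC(=O)/C(C)=C\C=C/[C@H](OC)[C@@H](OC(N)=O)/C(C)=C\[C@H](C)[C@@H](OC)C(=O)OC(=O)OC(C)(C)C)c1OC | intermediate
39 | macrocyclic C12 ketone (18,21-di-O-methyl-12-demethoxy-12-oxo derivative of the target) | O=C1C[C@H](C)[C@@H](OC)c2cc(OC)cc(c2OC)NC(=O)/C(C)=C\C=C/[C@H](OC)[C@@H](OC(N)=O)/C(C)=C\[C@H](C)[C@H]1OC | intermediate
40 | macrocyclic (12S)-alcohol (12-O-demethyl-18,21-di-O-methyl derivative of the target) | O[C@H]1C[C@H](C)[C@@H](OC)c2cc(OC)cc(c2OC)NC(=O)/C(C)=C\C=C/[C@H](OC)[C@@H](OC(N)=O)/C(C)=C\[C@H](C)[C@H]1OC | intermediate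
41 | 18,21-di-O-methyl ether of the target | CO[C@H]1C[C@H](C)[C@@H](OC)c2cc(OC)cc(c2OC)NC(=O)/C(C)=C\C=C/[C@H](OC)[C@@H](OC(N)=O)/C(C)=C\[C@H](C)[C@H]1OC | intermediate
42 | benzoquinone corresponding to the target | CO[C@H]1C[C@H](C)[C@@H](OC)C2=CC(=O)C=C(NC(=O)/C(C)=C\C=C/[C@H](OC)[C@@H](OC(N)=O)/C(C)=C\[C@H](C)[C@H]1OC)C2=O | intermediate
43 | target hydroquinone (2Z,4Z,8Z; 6S,7S,10S,11R,12S,14S,15R) | CO[C@H]1[C@@H](OC)C[C@H](C)[C@@H](OC)c2cc(O)cc(c2O)NC(=O)/C(C)=C\C=C/[C@H](OC)[C@@H](OC(N)=O)/C(C)=C\[C@@H]1C | target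

**Step count and risks**

Total step count: 28. Longest linear sequence: 17 (steps 1–4, 6–9, 12, 21–28).

The three steps most likely to fail:

Step 25 (radical ring closure): the alkyl radical may be reduced, may add to the dienamide, or may couple between molecules before it finds its own acyl–nickel centre, and the α-methoxy acyl–nickel species may lose CO. The fallback sets out from bromo acid 37 and comes back at ketone 39. The acid is esterified with ethanethiol (EDC, DMAP cat.) to the S-ethyl thioester F1. Activated Zn (LiCl, THF) is inserted into the C13–Br bond to give the alkylzinc bromide F2. The ring is then closed by a polar palladium-catalysed thioester–organozinc (Fukuyama) coupling with PdCl2(PPh3)2 under high dilution, which gives macrocyclic ketone 39.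

Step 16 (α-iodo Wittig olefination): yields and Z:E ratios are often moderate, and the basic ylide can epimerise C10 or eliminate the β-methoxy group. The fallback sets out from aldehyde 24 and comes back at enal 26. Ramirez olefination (CBr4, PPh3, CH2Cl2, 0 °C) gives the 1,1-dibromoalkene F3. Trans-selective palladium-catalysed Negishi monomethylation (MeZnCl, Pd(t-Bu3P)2, THF, 0 °C) replaces the bromine trans to C10 and gives the (Z)-2-bromoalkene F4, with bromine cis to C10. Formylation of F4 as in step 17 returns enal 26.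

Step 21 (Hiyama–Denmark union): protodesilylation or loss of Z geometry at C4=C5 is possible with this hindered, heteroatom-rich siloxane. The fallback sets out from siloxane 32 (and amide 19) and comes back at diol 33. Iododesilylation of 32 with N-iodosuccinimide ((CF3)2CHOH, 0 °C; KF, MeOH work-up) gives, with retention, the (Z)-vinyl iodide F5. Amide 19 is converted with Me3SnSnMe3 and Pd(PPh3)4 into the (Z)-alkenylstannane F6. Stille coupling of F5 with F6 (Pd2(dba)3, AsPh3, CuI, DMF, 20 °C) gives diol 33.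

Further compounds
F1 | step 25 | S-ethyl thioester of bromo acid 37 | BrC[C@H](C)[C@@H](OC)c1cc(OC)cc(NC(=O)/C(C)=C\C=C/[C@H](OC)[C@@H](OC(N)=O)/C(C)=C\[C@H](C)[C@@H](OC)C(=O)SCC)c1OC
F2 | step 25 | C13 alkylzinc bromide of thioester F1 | Br[Zn]C[C@H](C)[C@@H](OC)c1cc(OC)cc(NC(=O)/C(C)=C\C=C/[C@H](OC)[C@@H](OC(N)=O)/C(C)=C\[C@H](C)[C@@H](OC)C(=O)SCC)c1OC
F3 | step 16 | ethyl (2R,3S)-5,5-dibromo-2-methoxy-3-methylpent-4-enoate | BrC(Br)=C[C@H](C)[C@@H](OC)C(=O)OCC
F4 | step 16 | ethyl (2R,3S,4Z)-5-bromo-2-methoxy-3-methylhex-4-enoate | Br/C(C)=C\[C@H](C)[C@@H](OC)C(=O)OCC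
F5 | step 21 | ethyl (2R,3S,4Z,6S,7S,8Z)-6-hydroxy-9-iodo-2,7-dimethoxy-3,5-dimethylnona-4,8-dienoate | I/C=C\[C@H](OC)[C@@H](O)/C(C)=C\[C@H](C)[C@@H](OC)C(=O)OCC
F6 | step 21 | (2Z)-N-{3-[(1R,2S)-3-hydroxy-1-methoxy-2-methylpropyl]-2,5-dimethoxyphenyl}-2-methyl-3-(trimethylstannyl)prop-2-enamide | OC[C@H](C)[C@@H](OC)c1cc(OC)cc(NC(=O)/C(C)=C\[Sn](C)(C)C)c1OC
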